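**Assumption:** the target has no stereocentre and no stereogenic double bond, so it is achiral and needs no enantiocontrol; compounds 1 and 8 are taken as purchasable.

## Retrosynthetic overview

1. Target 13 ⇒ 12 ⇒ 11: chelation-controlled 5-O-demethylation and 2'-O-debenzylation come last.
2. 11 ⇒ 7 + 9: the C2–C1' bond is made by a new Pd-catalysed C2-arylation of a 3-hydroxychromone enolate, which attaches the B ring.
3. 7 ⇒ 5 (C3–O via epoxide) ⇒ 3 + one carbon from DMF-DMA, which closes the pyranone C ring.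
4. 3 ⇒ 1 (A ring bought, acylated and ortho-demethylated); 9 ⇒ 8 (B ring bought, O-benzylated).
5. Ring order: A ring (bought) → C ring (step 2) → B ring joined (step 5).

## Route

Step 1
Reactants: 1 1,2,3,5-tetramethoxybenzene
Product: 3 1-(2-hydroxy-3,4,6-trimethoxyphenyl)ethan-1-one, via 2,3,4,6-tetramethoxyacetophenone 2 (not isolated)
Conditions: AcCl (1.2 equiv), AlCl3 (2.5 equiv), Et2O, 0 °C → rt; aq. HCl work-up
Reagents that add atoms: acetyl chloride, CC(Cl)=O
Why: Friedel–Crafts acylation at the only free (doubly activated) position, then AlCl3-chelation-controlled ortho-demethylation, which selects the buttressed 2-OMe (flanked by C=O and 3-OMe) over the 6-OMe.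

Step 2
Reactants: 3 1-(2-hydroxy-3,4,6-trimethoxyphenyl)ethan-1-one
Product: 5 5,7,8-trimethoxy-4H-chromen-4-one, via enaminone 4 (not isolated)
Conditions: DMF-DMA (2 equiv), toluene, 100 °C; evaporate; AcOH, 90 °C
Reagents that add atoms: N,N-dimethylformamide dimethyl acetal, COC(OC)N(C)C
Why: Enaminone condensation at the acetyl CH3, then acid-promoted conjugate addition of the only free phenol and loss of Me2NH (enaminone chromone synthesis), which fixes the 5,7,8-pattern.

Step 3
Reactants: 5 5,7,8-trimethoxy-4H-chromen-4-one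
Product: 7 3-hydroxy-5,7,8-trimethoxy-4H-chromen-4-one, via 2,3-epoxychromanone 6 (not isolated)
Conditions: DMDO (ca. 0.07 M in acetone, 1.5 equiv), CH2Cl2, 0 °C → rt; then p-TsOH·H2O (cat.), CH2Cl2, rt
Reagents that add atoms: dimethyldioxirane, CC1(C)OO1
Why: Electrophilic dioxirane epoxidation of the electron-rich enol-ether C2=C3 bond, then acid-catalysed epoxide-to-enol isomerisation through the C2 oxocarbenium ion; the racemic cis-epoxide stereocentres vanish.

Step 4
Reactants: 8 2-bromo-5-methoxyphenol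
Product: 9 2-(benzyloxy)-1-bromo-4-methoxybenzene
Conditions: BnBr (1.1 equiv), K2CO3 (1.5 equiv), DMF, 60 °C
Reagents that add atoms: benzyl bromide, BrCc1ccccc1
Why: Williamson ether synthesis on the phenoxide; the aryl bromide is inert to SN2 conditions.

Step 5
Reactants: 7 3-hydroxy-5,7,8-trimethoxy-4H-chromen-4-one; 9 2-(benzyloxy)-1-bromo-4-methoxybenzene
Product: 11 2-[2-(benzyloxy)-4-methoxyphenyl]-3-hydroxy-5,7,8-trimethoxy-4H-chromen-4-one, via 2-arylchromane-3,4-dione 10 (not isolated)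
Conditions: 7 (1.2 equiv), 9 (1.0 equiv), Pd2(dba)3 (2.5 mol %), Xantphos (6 mol %), K3PO4 (2.5 equiv, anhydrous), 1,4-dioxane, 100 °C, Ar; aq. NH4Cl work-up
Reagents that add atoms: none
Why: Proposed new method: Pd(0)/Xantphos-catalysed C2-arylation of a 3-hydroxychromone enolate, not yet shown for 3-hydroxychromones or other cyclic 1,2-dione enols; 7 is the enol of a chromane-3,4-dione whose C2 is the nucleophilic α-carbon (the position where 3-hydroxy-4-pyranones such as kojic acid undergo Mannich and aldol reactions), so oxidative addition of 9, bromide/enolate exchange, O-to-C2 shift of Pd and C–C reductive elimination give dione 10, which tautomerises irreversibly to pyranone 11 (its transient racemic C2 centre is lost); the wide-bite-angle bisphosphine blocks κ2-O,O chelation by the hydroxypyranonate and disfavours C–O reductive elimination, and the product has no C2–H left for a second arylation; closest known reaction type is Pd-catalysed α-arylation of ketone and cyclic 1,3-dione enolates and ortho-C-arylation of naphtholates with aryl bromides.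

Step 6
Reactants: 11 2-[2-(benzyloxy)-4-methoxyphenyl]-3-hydroxy-5,7,8-trimethoxy-4H-chromen-4-one
Product: 12 3-hydroxy-2-(2-hydroxy-4-methoxyphenyl)-5,7,8-trimethoxy-4H-chromen-4-one
Conditions: H2 (1 atm), 10% Pd/C, EtOAc–MeOH, rt
Reagents that add atoms: none
Why: Hydrogenolysis of the benzyl aryl ether; the vinylogous-ester C2=C3 bond and the aryl methyl ethers are not reduced under these conditions.

Step 7
Reactants: 12 3-hydroxy-2-(2-hydroxy-4-methoxyphenyl)-5,7,8-trimethoxy-4H-chromen-4-one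
Product: 13 3,5-dihydroxy-2-(2-hydroxy-4-methoxyphenyl)-7,8-dimethoxy-4H-chromen-4-one (target)
Conditions: BCl3 (1 M in CH2Cl2, 4 equiv), CH2Cl2, −40 → 0 °C; then H2O/1 M HCl, rt
Reagents that add atoms: none
Why: Chelation-controlled Lewis-acid demethylation: boron bridges C4=O and the peri 5-OMe and chloride removes that methyl by SN2, while the non-chelating 7-, 8- and 4'-OMe groups survive at ≤0 °C.

## Compound list

1 | 1,2,3,5-tetramethoxybenzene | COc1cc(OC)c(OC)c(OC)c1 | starting material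
2 | 1-(2,3,4,6-tetramethoxyphenyl)ethan-1-one | CC(=O)c1c(OC)c(OC)c(OC)cc1OC | intermediate (not isolated)
3 | 1-(2-hydroxy-3,4,6-trimethoxyphenyl)ethan-1-one | CC(=O)c1c(O)c(OC)c(OC)cc1OC | intermediate
4 | (E)-3-(dimethylamino)-1-(2-hydroxy-3,4,6-trimethoxyphenyl)prop-2-en-1-one | CN(C)/C=C/C(=O)c1c(O)c(OC)c(OC)cc1OC | intermediate (not isolated)
5 | 5,7,8-trimethoxy-4H-chromen-4-one | COc1cc(OC)c2c(=O)ccoc2c1OC | intermediate
6 | rac-2,3-epoxy-5,7,8-trimethoxychroman-4-one (oxirane necessarily cis-fused, racemic) | COc1cc(OC)c2C(=O)C3OC3Oc2c1OC | intermediate (not isolated)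
7 | 3-hydroxy-5,7,8-trimethoxy-4H-chromen-4-one | COc1cc(OC)c2c(=O)c(O)coc2c1OC | intermediate
8 | 2-bromo-5-methoxyphenol | COc1ccc(Br)c(O)c1 | starting material
9 | 2-(benzyloxy)-1-bromo-4-methoxybenzene | COc1ccc(Br)c(OCc2ccccc2)c1 | intermediate
10 | rac-2-[2-(benzyloxy)-4-methoxyphenyl]-5,7,8-trimethoxychromane-3,4-dione (keto tautomer of 11, C2 racemic) | COc1ccc(C2Oc3c(OC)c(OC)cc(OC)c3C(=O)C2=O)c(OCc2ccccc2)c1 | intermediate (not isolated)
11 | 2-[2-(benzyloxy)-4-methoxyphenyl]-3-hydroxy-5,7,8-trimethoxy-4H-chromen-4-one | COc1ccc(-c2oc3c(OC)c(OC)cc(OC)c3c(=O)c2O)c(OCc2ccccc2)c1 | intermediate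
12 | 3-hydroxy-2-(2-hydroxy-4-methoxyphenyl)-5,7,8-trimethoxy-4H-chromen-4-one | COc1ccc(-c2oc3c(OC)c(OC)cc(OC)c3c(=O)c2O)c(O)c1 | intermediate
13 | 3,5-dihydroxy-2-(2-hydroxy-4-methoxyphenyl)-7,8-dimethoxy-4H-chromen-4-one (3,5,2'-trihydroxy-7,8,4'-trimethoxyflavone, achiral) | COc1ccc(-c2oc3c(OC)c(OC)cc(O)c3c(=O)c2O)c(O)c1 | target

## Step count and risks

Total steps: 7. Longest linear sequence: 6 (steps 1, 2, 3, 5, 6, 7); step 4 is a one-step side branch.

**Step 5 (the new arylation).** The main risks are O-arylation to a 3-aryloxychromone and an unreactive O,O-chelated Pd enolate. The fallback uses known chemistry only, sets out from 3 and 9 and comes back at 11. Bromine–lithium exchange on 9 (n-BuLi, THF, −78 °C) and a DMF quench give 2-(benzyloxy)-4-methoxybenzaldehyde F1. Claisen–Schmidt condensation of 3 with this aldehyde (KOH, EtOH, rt) gives (E)-3-[2-(benzyloxy)-4-methoxyphenyl]-1-(2-hydroxy-3,4,6-trimethoxyphenyl)prop-2-en-1-one F2. Oxidative cyclisation (cat. I2, DMSO, 130 °C) gives 2-[2-(benzyloxy)-4-methoxyphenyl]-5,7,8-trimethoxy-4H-chromen-4-one F3; alkaline H2O2 is avoided because 6'-methoxy-2'-hydroxychalcones give aurones. DMDO in acetone/CH2Cl2 then gives rac-2-[2-(benzyloxy)-4-methoxyphenyl]-2,3-epoxy-5,7,8-trimethoxychroman-4-one F4, which is not isolated and which catalytic p-TsOH isomerises to 11.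

**Step 3 (DMDO oxidation of the 2-unsubstituted chromone).** The risks are competing oxidation of the electron-rich A ring and a labile epoxide. The fallback sets out from 4 (made from 3 as in step 2 and isolated by evaporation) and comes back at 7. Iodocyclisation of 4 (I2, CHCl3, rt) gives 3-iodo-5,7,8-trimethoxy-4H-chromen-4-one F5. Miyaura borylation (B2pin2, PdCl2(dppf), KOAc, dioxane, 80 °C) gives 5,7,8-trimethoxy-3-(4,4,5,5-tetramethyl-1,3,2-dioxaborolan-2-yl)-4H-chromen-4-one F6. Oxidation of the C–B bond (NaBO3·4H2O, THF–H2O, rt) gives 7.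

**Step 7 (selective 5-O-demethylation).** The risks are cleavage of the buttressed 8-OMe and sluggish reaction because the 3-O–boron chelate occupies the carbonyl. The fallback sets out from 12 and comes back at 13. Acetylation (Ac2O, pyridine, rt) gives 2-[2-(acetyloxy)-4-methoxyphenyl]-5,7,8-trimethoxy-4-oxo-4H-chromen-3-yl acetate F7, which leaves C4=O/5-OMe as the only chelating site. AlCl3 in MeCN at 50 °C then gives 2-[2-(acetyloxy)-4-methoxyphenyl]-5-hydroxy-7,8-dimethoxy-4-oxo-4H-chromen-3-yl acetate F8. Methanolysis (K2CO3, MeOH, 0 °C, N2) gives 13.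

## Further compounds

F1 | step 5 | 2-(benzyloxy)-4-methoxybenzaldehyde | COc1ccc(C=O)c(OCc2ccccc2)c1
F2 | step 5 | (E)-3-[2-(benzyloxy)-4-methoxyphenyl]-1-(2-hydroxy-3,4,6-trimethoxyphenyl)prop-2-en-1-one | COc1ccc(/C=C/C(=O)c2c(O)c(OC)c(OC)cc2OC)c(OCc2ccccc2)c1
F3 | step 5 | 2-[2-(benzyloxy)-4-methoxyphenyl]-5,7,8-trimethoxy-4H-chromen-4-one | COc1ccc(-c2cc(=O)c3c(OC)cc(OC)c(OC)c3o2)c(OCc2ccccc2)c1
F4 | step 5 | rac-2-[2-(benzyloxy)-4-methoxyphenyl]-2,3-epoxy-5,7,8-trimethoxychroman-4-one | COc1ccc(C23OC2C(=O)c2c(OC)cc(OC)c(OC)c2O3)c(OCc2ccccc2)c1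
F5 | step 3 | 3-iodo-5,7,8-trimethoxy-4H-chromen-4-one | COc1cc(OC)c2c(=O)c(I)coc2c1OC
F6 | step 3 | 5,7,8-trimethoxy-3-(4,4,5,5-tetramethyl-1,3,2-dioxaborolan-2-yl)-4H-chromen-4-one | COc1cc(OC)c2c(=O)c(B3OC(C)(C)C(C)(C)O3)coc2c1OC
F7 | step 7 | 2-[2-(acetyloxy)-4-methoxyphenyl]-5,7,8-trimethoxy-4-oxo-4H-chromen-3-yl acetate | COc1ccc(-c2oc3c(OC)c(OC)cc(OC)c3c(=O)c2OC(C)=O)c(OC(C)=O)c1
F8 | step 7 | 2-[2-(acetyloxy)-4-methoxyphenyl]-5-hydroxy-7,8-dimethoxy-4-oxo-4H-chromen-3-yl acetate | COc1ccc(-c2oc3c(OC)c(OC)cc(O)c3c(=O)c2OC(C)=O)c(OC(C)=O)c1
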